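## The problem

Moracin Q (18) is a 2-arylbenzofuran with no stereocentre, so the synthesis is a problem of regiochemistry and functional-group tolerance, not of stereocontrol. Ring A (the benzo ring) carries three different substituents on adjacent carbons: the 3-methyl-2-oxobutyl chain at C4, a methoxy group at C5 and a free hydroxyl at C6. Only C7 bears hydrogen, so stepwise substitution of a preformed benzofuran would have to tell C4 from C7 and the C5 oxygen from the C6 oxygen. Ring C is a plain 5-substituted resorcinol joined to C2 of the furan (ring B), a bond that cross-coupling forms easily. The groups that limit the reagents are the enolisable ketone one carbon away from an electron-rich arene, three phenols of which one must stay distinct from a methyl ether, and the acid- and oxidation-sensitive 2-arylbenzofuran. The feature that opens a short route is the sequence C7(H)–C6(OH)–C5(OMe)–C4(C) between the two furan carbons C7a and C3a. These six carbons can be read as a ketene (C6=C7) on C7a, the furan bond C7a=C3a, and an enol ether (C4=C5) on C3a. Such a triene closes between C5 and C6 by a six-electron electrocyclisation and enolises to the C6 phenol with C5 already methylated; the ketene comes from a 2-(diazoacetyl)furan by Wolff rearrangement, so ring A reduces to a 2,3,5-trisubstituted furan.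

## Retrosynthesis

**18 back to 16.** The two benzyl–oxygen bonds of ring C are cut to give dibenzyl ether 17, and the ketone is then masked as the dioxolane 16. Benzyl ethers are chosen because the aryl bromide 8 that carries them is commercial and hydrogenolysis frees a resorcinol without touching a benzofuran. The dioxolane is not an added protecting group; it is the form in which the side-chain carbonyl is first made. The C6 hydroxyl needs no protection. The forward steps ask only for dilute acid and then hydrogen over Pd/C.

**16 back to 13.** Ring A is opened between C5 and C6 (dienone 15, then furylketene 14), and the C7–C7a bond is returned to the carbonyl carbon, which gives diazoketone 13. The neighbouring cuts, C3a–C4 by acid cyclisation or a furan C–O or C2=C3 bond, leave a fully substituted benzene or an ambiguous polycarbonyl chain to be made. This cut turns all of ring A into two side arms on a furan, and the C5/C6 oxygen pattern follows from connectivity alone. The forward reaction must produce the ketene cleanly and let it cyclise before anything else traps it.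

**13 back to 10.** The bond between the furoyl carbon and the diazo carbon is cut. It is made by acylation of the simplest diazoalkane with the mixed carbonic anhydride 12 of acid 11, which comes from methyl ester 10 by saponification. The mixed-anhydride route is preferred to the acid chloride because it generates no hydrogen chloride near the enol ether and the dioxolane. The forward steps must keep the pH above about 4.

**10 back to 9.** The enol ether double bond is cut to ketone 9 by a retro-Wittig methoxymethylenation. This sets the enol ether carbon (future C5) on the furyl ketone carbon (future C4) in one step, and its geometry does not matter because both isomers converge in the ring closure. The forward reaction must add to an enolisable, moderately hindered ketone without opening the neighbouring ketal.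

**9 back to 7 and 8.** The bond between furan C5 and ring C is cut to furan 7 and bromide 8, to be joined by direct C–H arylation at the only free α-position of the furan. The arylation is placed here and not on bromofuroate 2, because in 2 the furan C–Br bond would compete with 8 for palladium. In 7 that bromide is already spent and no enol ether is yet present to undergo Heck chemistry.

**7 back to 1, 3 and 5.** The two ketal C–O bonds are cut to ynone 4 and ethylene glycol 5 (double conjugate addition). The two C–C bonds at the ynone carbonyl are then cut to methyl 3-bromofuran-2-carboxylate 2, 3-methylbut-1-yne 3 and a one-carbon carbonyl unit (carbonylative alkynylation). Ester 2 comes from commercial acid 1. The ynone delivers a 1,3-dicarbonyl chain in which the distal ketone is ketalised regiospecifically and without acid, so the two carbonyls never have to be told apart. All four starting materials 1, 3, 5 and 8 are commercial.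

## Roads not taken

**Alternative 1:** Cut the furan C2=C3 bond. An ortho-acyloxybenzyl phosphonium salt A2 is treated with Et3N; the ylide carbon (future C3) attacks the neighbouring aryl ester carbonyl (future C2) and, after loss of triphenylphosphine oxide, gives the 4-prenyl benzofuran A1.
- Merits: this is the most secure way to close a 2-arylbenzofuran. It is mild and convergent, and its key step is better precedented than the photochemical step chosen here.
- Weak points: A2 is a benzene with five different substituents in a row (phosphoniomethyl, prenyl, methoxy, benzyloxy, acyloxy), and its regiocontrolled preparation is the real problem, which the key step does not touch. The benzylic bromination or hydrobromination needed for the phosphonium salt endangers the prenyl group. After ring closure the prenyl group still needs hydroboration and oxidation to reach the isopropyl ketone.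
- Comparison: if the arene were in hand, this road would be the safer one. The chosen plan offers instead an arm-by-arm assembly of the same substitution pattern on a commercial furan, with the C6 hydroxyl emerging free.

**Alternative 2:** Cut the C3a–C4 bond. A furan carrying a 4-methoxy-3,5-dioxohexanoate chain, A4, is heated with p-toluenesulfonic acid in toluene; the furan β-carbon attacks the C4 ketone, and water loss and enolisation give benzofuranol ester A3.
- Merits: it also builds ring A on a furan and places the C5 methoxy and C6 hydroxyl through the chain. It needs neither a diazo compound nor light.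
- Weak points: a 3,5-dioxo ester under acid closes readily through oxygen to a 4-hydroxy-2-pyranone. The furan β-position is a weak nucleophile, and an aryl furan does not tolerate hot acid well. A3 carries an acetate arm, which must still be turned into the isopropyl ketone (amide formation and Grignard addition with the phenol protected).
- Comparison: this road is operationally simpler in its key step. The chosen plan answers with a pericyclic ring closure whose regiochemistry cannot go astray and with a side chain that is already complete.

**Alternative 3:** Cut the C1'–C6' bond of ring C. A 1-(benzofuran-2-yl)hexane-1,3,5-trione A6 is folded with aqueous KOH; the terminal methyl attacks the aryl ketone, and dehydration and enolisation give the free resorcinol A5.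
- Merits: the cyclisation is biomimetic and well known for aryl triketones, and ring C needs no protecting groups.
- Weak points: the key step builds the one ring that can be bought (bromide 8). The fully substituted ring A must already be present in A6, so the hard part is left unsolved. The triketone can also close to a 4-pyranone, and a benzofuran-2-carboxylate has to be made to acylate the acetylacetone dianion.
- Comparison: this road is better in protecting-group economy on ring C. The chosen plan is better where it counts, in ring A, and pays only one hydrogenolysis for ring C.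

Key step: step 8

Remark on the chemistry: the methoxymethylenation in step 5 is expected to give both enol ether geometries. Compounds 10–14 are named and drawn as the E isomer, and the mixture is carried on, since both isomers give the same phenol in step 8.

## Route

Step 1
Reactants: 1 3-bromofuran-2-carboxylic acid
Product: 2 methyl 3-bromofuran-2-carboxylate
Conditions: MeOH, H2SO4 (cat.), reflux
Reagents that add atoms: methanol, CO
Why: Fischer esterification; the electron-poor bromofuroic acid tolerates hot acidic methanol, and the methyl ester masks the acid through the palladium and ylide steps.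

Step 2
Reactants: 2 methyl 3-bromofuran-2-carboxylate; 3 3-methylbut-1-yne
Product: 4 methyl 3-(4-methylpent-2-ynoyl)furan-2-carboxylate
Conditions: Pd(OAc)2 (2 mol%), n-BuP(1-adamantyl)2 (6 mol%), K2CO3, CO (10 bar), DMF, 100 °C, autoclave
Reagents that add atoms: carbon monoxide, [C-]#[O+]
Why: Carbonylative Sonogashira coupling of an activated heteroaryl bromide: zerovalent palladium inserts into the C–Br bond, CO insertion under pressure outruns alkyne transfer, and the copper-free system suppresses the direct alkynylation; the sealed vessel holds the volatile alkyne.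

Step 3
Reactants: 4 methyl 3-(4-methylpent-2-ynoyl)furan-2-carboxylate; 5 ethylene glycol
Product: 7 methyl 3-{[2-(propan-2-yl)-1,3-dioxolan-2-yl]acetyl}furan-2-carboxylate, via hydroxyethoxy enone 6 (not isolated)
Conditions: 5 (5 equiv), K2CO3 (0.2 equiv), MeCN, 25 to 50 °C
Reagents that add atoms: none
Why: Base-catalysed double oxa-Michael addition: the glycol adds to the ynone β-carbon to give vinylogous ester 6, whose pendant hydroxyl closes 5-exo-trig on the same carbon, so the ketal forms only at the isopropyl-bearing carbon, without acid, and the furyl ketone stays free.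

Step 4
Reactants: 7 methyl 3-{[2-(propan-2-yl)-1,3-dioxolan-2-yl]acetyl}furan-2-carboxylate; 8 1,3-bis(benzyloxy)-5-bromobenzene
Product: 9 methyl 5-[3,5-bis(benzyloxy)phenyl]-3-{[2-(propan-2-yl)-1,3-dioxolan-2-yl]acetyl}furan-2-carboxylate
Conditions: Pd(OAc)2 (2 mol%), KOAc (2 equiv), DMA, 130 °C
Reagents that add atoms: none
Why: Direct C–H arylation by acetate-assisted concerted metalation–deprotonation at the only α C–H of the furan, as established for 2-furoates; bromide 8 is the sole oxidative-addition partner because the furan bromide was spent in step 2, and KOAc is too weak for ketone α-arylation.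

Step 5
Reactants: 9 methyl 5-[3,5-bis(benzyloxy)phenyl]-3-{[2-(propan-2-yl)-1,3-dioxolan-2-yl]acetyl}furan-2-carboxylate
Product: 10 methyl 5-[3,5-bis(benzyloxy)phenyl]-3-[(1E)-1-methoxy-3-[2-(propan-2-yl)-1,3-dioxolan-2-yl]prop-1-en-2-yl]furan-2-carboxylate
Conditions: Ph3P(CH2OMe)Cl, KN(SiMe3)2, THF, 0 °C; then 9, 0 to 25 °C
Reagents that add atoms: (methoxymethyl)triphenylphosphonium chloride, COC[P+](c1ccccc1)(c1ccccc1)c1ccccc1.[Cl-]
Why: Wittig methoxymethylenation; the small, reactive, salt-free ylide adds to the electron-poor furyl ketone faster than it enolises it and leaves the methyl ester alone, and the E/Z ratio is irrelevant because both isomers converge in step 8.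

Step 6
Reactants: 10 methyl 5-[3,5-bis(benzyloxy)phenyl]-3-[(1E)-1-methoxy-3-[2-(propan-2-yl)-1,3-dioxolan-2-yl]prop-1-en-2-yl]furan-2-carboxylate
Product: 11 5-[3,5-bis(benzyloxy)phenyl]-3-[(1E)-1-methoxy-3-[2-(propan-2-yl)-1,3-dioxolan-2-yl]prop-1-en-2-yl]furan-2-carboxylic acid
Conditions: LiOH·H2O, THF/MeOH/H2O, 25 °C; then 1 M HCl to pH 4–5, 0 °C, EtOAc
Reagents that add atoms: lithium hydroxide, [Li+].[OH-]
Why: Ester saponification; enol ether, dioxolane and benzyl ethers are inert to hydroxide, and the cold two-phase acidification stops at a pH where neither acetal-type group hydrolyses at a relevant rate.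

Step 7
Reactants: 11 5-[3,5-bis(benzyloxy)phenyl]-3-[(1E)-1-methoxy-3-[2-(propan-2-yl)-1,3-dioxolan-2-yl]prop-1-en-2-yl]furan-2-carboxylic acid
Product: 13 1-{5-[3,5-bis(benzyloxy)phenyl]-3-[(1E)-1-methoxy-3-[2-(propan-2-yl)-1,3-dioxolan-2-yl]prop-1-en-2-yl]furan-2-yl}-2-diazoethan-1-one, via mixed carbonic anhydride 12 (not isolated)
Conditions: i-BuOCOCl, N-methylmorpholine, THF, −15 °C; then CH2N2, Et2O, 0 to 25 °C
Reagents that add atoms: diazomethane, C=[N+]=[N-]
Why: First half of the Arndt–Eistert sequence: the carboxylate is activated as the isobutyl carbonic anhydride under buffered, chloride-free conditions and acylates diazomethane at the furoyl carbonyl, so no acid reaches the enol ether or the ketal.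

Step 8
Reactants: 13 1-{5-[3,5-bis(benzyloxy)phenyl]-3-[(1E)-1-methoxy-3-[2-(propan-2-yl)-1,3-dioxolan-2-yl]prop-1-en-2-yl]furan-2-yl}-2-diazoethan-1-one
Product: 16 2-[3,5-bis(benzyloxy)phenyl]-5-methoxy-4-{[2-(propan-2-yl)-1,3-dioxolan-2-yl]methyl}-1-benzofuran-6-ol, via furylketene 14 (not isolated), via 5H-benzofuran-6-one 15 (not isolated)
Conditions: hν (365 nm LED or Hg lamp through Pyrex), dry degassed ClCH2CH2Cl (0.01 M), 25 °C; then 80 °C, 1 h
Reagents that add atoms: none
Why: Excitation of 13 expels dinitrogen with a 1,2-shift of the furan carbon (C7a) from the carbonyl carbon to the diazo carbon (C7), a photochemical Wolff rearrangement that gives furylketene 14. In 14 the ketene C6=C7 bond, the furan C7a=C3a bond and the enol ether C4=C5 bond form a hexatriene whose central alkene is held cis by the furan. Ring A, a six-membered carbocycle, closes by a thermally allowed disrotatory six-electron electrocyclisation that forms the C5–C6 bond and gives dienone 15. Dienone 15 has a hydrogen at C5 and enolises irreversibly to phenol 16, which restores the furan and creates the benzene ring. The closest known reaction type is the photo-Wolff, dienylketene electrocyclisation and tautomerisation sequence that ends the Danheiser benzannulation, in which furan and other heteroarene double bonds are known to serve as the central alkene, together with the naphthol synthesis from ortho-vinylaryl diazoketones. No stereocentre results, since the C5 centre of 15 is transient and is erased by enolisation. The selectivity needed is cyclisation of the ketene ahead of dimerisation, trapping or carbene chemistry; the fixed adjacency of the two arms, the high dilution in a dry aprotic solvent and light of a wavelength that the product absorbs only weakly secure it. Regiochemistry is fixed by connectivity, and the E isomer, with hydrogen turned inward at C5, closes fastest while the Z isomer converges on the same phenol.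

Step 9
Reactants: 16 2-[3,5-bis(benzyloxy)phenyl]-5-methoxy-4-{[2-(propan-2-yl)-1,3-dioxolan-2-yl]methyl}-1-benzofuran-6-ol
Product: 17 1-{2-[3,5-bis(benzyloxy)phenyl]-6-hydroxy-5-methoxy-1-benzofuran-4-yl}-3-methylbutan-2-one
Conditions: 1 M HCl, THF, 25 °C
Reagents that add atoms: water, O
Why: Acid-catalysed hydrolysis of a dialkyl ketone dioxolane; dilute acid at room temperature is too mild to make the liberated ketone attack C3 of the benzofuran, and benzyl and methyl ethers are untouched.

Step 10
Reactants: 17 1-{2-[3,5-bis(benzyloxy)phenyl]-6-hydroxy-5-methoxy-1-benzofuran-4-yl}-3-methylbutan-2-one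
Product: 18 moracin Q, 1-[2-(3,5-dihydroxyphenyl)-6-hydroxy-5-methoxy-1-benzofuran-4-yl]-3-methylbutan-2-one
Conditions: H2 (1 atm), Pd/C (10%), EtOAc/MeOH, 25 °C
Reagents that add atoms: none
Why: Catalytic hydrogenolysis of the two aryl benzyl ethers; at atmospheric pressure the dialkyl ketone and the benzofuran C2=C3 bond are not reduced if the reaction is stopped at complete debenzylation.

## Compound list

1 | 3-bromofuran-2-carboxylic acid | OC(=O)c1occc1Br | starting material
2 | methyl 3-bromofuran-2-carboxylate | COC(=O)c1occc1Br | intermediate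
3 | 3-methylbut-1-yne | CC(C)C#C | starting material
4 | methyl 3-(4-methylpent-2-ynoyl)furan-2-carboxylate | COC(=O)c1occc1C(=O)C#CC(C)C | intermediate
5 | ethylene glycol (ethane-1,2-diol) | OCCO | starting material
6 | methyl 3-[(2E)-3-(2-hydroxyethoxy)-4-methylpent-2-enoyl]furan-2-carboxylate | COC(=O)c1occc1C(=O)/C=C(/OCCO)C(C)C | intermediate (not isolated)
7 | methyl 3-{[2-(propan-2-yl)-1,3-dioxolan-2-yl]acetyl}furan-2-carboxylate | COC(=O)c1occc1C(=O)CC1(C(C)C)OCCO1 | intermediate
8 | 1,3-bis(benzyloxy)-5-bromobenzene | Brc1cc(OCc2ccccc2)cc(OCc2ccccc2)c1 | starting material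
9 | methyl 5-[3,5-bis(benzyloxy)phenyl]-3-{[2-(propan-2-yl)-1,3-dioxolan-2-yl]acetyl}furan-2-carboxylate | COC(=O)c1oc(-c2cc(OCc3ccccc3)cc(OCc3ccccc3)c2)cc1C(=O)CC1(C(C)C)OCCO1 | intermediate
10 | methyl 5-[3,5-bis(benzyloxy)phenyl]-3-[(1E)-1-methoxy-3-[2-(propan-2-yl)-1,3-dioxolan-2-yl]prop-1-en-2-yl]furan-2-carboxylate | COC(=O)c1oc(-c2cc(OCc3ccccc3)cc(OCc3ccccc3)c2)cc1/C(CC1(C(C)C)OCCO1)=C/OC | intermediate
11 | 5-[3,5-bis(benzyloxy)phenyl]-3-[(1E)-1-methoxy-3-[2-(propan-2-yl)-1,3-dioxolan-2-yl]prop-1-en-2-yl]furan-2-carboxylic acid | OC(=O)c1oc(-c2cc(OCc3ccccc3)cc(OCc3ccccc3)c2)cc1/C(CC1(C(C)C)OCCO1)=C/OC | intermediate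
12 | 5-[3,5-bis(benzyloxy)phenyl]-3-[(1E)-1-methoxy-3-[2-(propan-2-yl)-1,3-dioxolan-2-yl]prop-1-en-2-yl]furan-2-carboxylic 2-methylpropyl carbonic anhydride | CC(C)COC(=O)OC(=O)c1oc(-c2cc(OCc3ccccc3)cc(OCc3ccccc3)c2)cc1/C(CC1(C(C)C)OCCO1)=C/OC | intermediate (not isolated)
13 | 1-{5-[3,5-bis(benzyloxy)phenyl]-3-[(1E)-1-methoxy-3-[2-(propan-2-yl)-1,3-dioxolan-2-yl]prop-1-en-2-yl]furan-2-yl}-2-diazoethan-1-one | [N-]=[N+]=CC(=O)c1oc(-c2cc(OCc3ccccc3)cc(OCc3ccccc3)c2)cc1/C(CC1(C(C)C)OCCO1)=C/OC | intermediate
14 | 2-{5-[3,5-bis(benzyloxy)phenyl]-3-[(1E)-1-methoxy-3-[2-(propan-2-yl)-1,3-dioxolan-2-yl]prop-1-en-2-yl]furan-2-yl}ethen-1-one | O=C=Cc1oc(-c2cc(OCc3ccccc3)cc(OCc3ccccc3)c2)cc1/C(CC1(C(C)C)OCCO1)=C/OC | intermediate (not isolated)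
15 | 2-[3,5-bis(benzyloxy)phenyl]-5-methoxy-4-{[2-(propan-2-yl)-1,3-dioxolan-2-yl]methyl}-1-benzofuran-6(5H)-one (racemic at C5) | COC1C(=O)C=C2OC(-c3cc(OCc4ccccc4)cc(OCc4ccccc4)c3)=CC2=C1CC1(C(C)C)OCCO1 | intermediate (not isolated)
16 | 2-[3,5-bis(benzyloxy)phenyl]-5-methoxy-4-{[2-(propan-2-yl)-1,3-dioxolan-2-yl]methyl}-1-benzofuran-6-ol | COc1c(O)cc2oc(-c3cc(OCc4ccccc4)cc(OCc4ccccc4)c3)cc2c1CC1(C(C)C)OCCO1 | intermediate
17 | 1-{2-[3,5-bis(benzyloxy)phenyl]-6-hydroxy-5-methoxy-1-benzofuran-4-yl}-3-methylbutan-2-one | COc1c(O)cc2oc(-c3cc(OCc4ccccc4)cc(OCc4ccccc4)c3)cc2c1CC(=O)C(C)C | intermediate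
18 | moracin Q, 1-[2-(3,5-dihydroxyphenyl)-6-hydroxy-5-methoxy-1-benzofuran-4-yl]-3-methylbutan-2-one | COc1c(O)cc2oc(-c3cc(O)cc(O)c3)cc2c1CC(=O)C(C)C | target

## Step count and risks

Total step count: 10. Longest linear sequence: 10 steps (1 to 18); compounds 3, 5 and 8 enter as purchased reagents.

**Key step (step 8).** The most likely failure is diversion of the excited diazoketone into carbene-type processes (cyclopropanation of the neighbouring enol ether, insertion into traces of water) or secondary photolysis of the 2-arylbenzofuran chromophore once it has formed. The fallback makes the same ketene 14 without light. It sets out from 13: Wolff rearrangement catalysed by PhCO2Ag with Et3N in MeOH at 25 °C should give methyl 2-{5-[3,5-bis(benzyloxy)phenyl]-3-[(1E)-1-methoxy-3-[2-(propan-2-yl)-1,3-dioxolan-2-yl]prop-1-en-2-yl]furan-2-yl}acetate F1, unless ring closure outruns methanol capture and gives 16 directly. LiOH then gives the corresponding furylacetic acid F2. Excess ClCO2Et with Et3N in THF (0 to 60 °C) dehydrates F2 to ketene 14, which cyclises through 15, and the phenol is captured as 2-[3,5-bis(benzyloxy)phenyl]-5-methoxy-4-{[2-(propan-2-yl)-1,3-dioxolan-2-yl]methyl}-1-benzofuran-6-yl ethyl carbonate F3. This is the known benzannulation of 3,5-dienoic acids under mixed-anhydride conditions. K2CO3 in MeOH cleaves the carbonate, and the route is rejoined at 16.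

**Step 2.** The likely failure is direct, non-carbonylative alkynylation at the electron-poor furylpalladium intermediate, or base-induced decay of the ynone at 100 °C. The fallback replaces palladium carbonylation by organomagnesium acylation. From 2, bromine–magnesium exchange with i-PrMgCl·LiCl (THF, −40 °C) gives methyl 3-(chloromagnesio)furan-2-carboxylate F4. Alkyne 3 is deprotonated with n-BuLi and trapped with N-methoxy-N-methylcarbamoyl chloride to give N-methoxy-N,4-dimethylpent-2-ynamide F5. Addition of F4 to F5 and a cold acidic quench return the route at 4.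

**Step 3.** The likely failure is stalling of the second conjugate addition at vinylogous ester 6, whose β-carbon is deactivated and carries the isopropyl group; transesterification of the methyl ester by the glycol is a lesser concern. The fallback brings the ketal in preformed and bypasses the ynone. Ethyl 4-methyl-3-oxopentanoate F6 is ketalised with 5 (TsOH, toluene, water removal) to ethyl 2-[2-(propan-2-yl)-1,3-dioxolan-2-yl]acetate F7. Treatment with MeNH(OMe)·HCl and i-PrMgCl converts F7 into N-methoxy-N-methyl-2-[2-(propan-2-yl)-1,3-dioxolan-2-yl]acetamide F8. The Grignard reagent F4, made from 2 as above, is added to F8 and the route is rejoined at 7.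

**Step 4.** The likely failure is thermal, base-induced opening of the β-keto ketal at 130 °C, together with sluggish oxidative addition of a bromide that is not electron-poor. The fallback separates C–H activation from coupling and runs both below 80 °C. From 7, borylation with B2pin2 catalysed by [Ir(OMe)(cod)]2 and 4,4'-di-tert-butyl-2,2'-bipyridine at the unhindered α C–H gives methyl 3-{[2-(propan-2-yl)-1,3-dioxolan-2-yl]acetyl}-5-(4,4,5,5-tetramethyl-1,3,2-dioxaborolan-2-yl)furan-2-carboxylate F9. Suzuki coupling with 8 (Pd(PPh3)4, K3PO4, dioxane/H2O, 70 °C) returns the route at 9.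

**Step 5.** The likely failure is deprotonation of the ketone by the basic ylide followed by β-elimination that opens the dioxolane, or attack of an alkoxide-type adduct on the neighbouring ester. The fallback removes the electrophilic ester first and changes the olefination type. From 9, LiOH gives 5-[3,5-bis(benzyloxy)phenyl]-3-{[2-(propan-2-yl)-1,3-dioxolan-2-yl]acetyl}furan-2-carboxylic acid F10. Its lithium salt is treated with lithiated (methoxymethyl)trimethylsilane (from Me3SiCH2OMe and s-BuLi, THF, −78 °C) in a Peterson olefination. The adduct, 5-[3,5-bis(benzyloxy)phenyl]-3-{2-hydroxy-1-methoxy-3-[2-(propan-2-yl)-1,3-dioxolan-2-yl]-1-(trimethylsilyl)propan-2-yl}furan-2-carboxylic acid F11, is kept as its dilithium salt and eliminated in the same flask with KOt-Bu on warming. Work-up at pH 4–5 returns the route at 11.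

## Further compounds

F1 | step 8 | methyl 2-{5-[3,5-bis(benzyloxy)phenyl]-3-[(1E)-1-methoxy-3-[2-(propan-2-yl)-1,3-dioxolan-2-yl]prop-1-en-2-yl]furan-2-yl}acetate | COC(=O)Cc1oc(-c2cc(OCc3ccccc3)cc(OCc3ccccc3)c2)cc1/C(CC1(C(C)C)OCCO1)=C/OC
F2 | step 8 | 2-{5-[3,5-bis(benzyloxy)phenyl]-3-[(1E)-1-methoxy-3-[2-(propan-2-yl)-1,3-dioxolan-2-yl]prop-1-en-2-yl]furan-2-yl}acetic acid | OC(=O)Cc1oc(-c2cc(OCc3ccccc3)cc(OCc3ccccc3)c2)cc1/C(CC1(C(C)C)OCCO1)=C/OC
F3 | step 8 | 2-[3,5-bis(benzyloxy)phenyl]-5-methoxy-4-{[2-(propan-2-yl)-1,3-dioxolan-2-yl]methyl}-1-benzofuran-6-yl ethyl carbonate | CCOC(=O)Oc1cc2oc(-c3cc(OCc4ccccc4)cc(OCc4ccccc4)c3)cc2c(CC2(C(C)C)OCCO2)c1OC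
F4 | step 2 | methyl 3-(chloromagnesio)furan-2-carboxylate | COC(=O)c1occc1[Mg]Cl
F5 | step 2 | N-methoxy-N,4-dimethylpent-2-ynamide | CON(C)C(=O)C#CC(C)C
F6 | step 3 | ethyl 4-methyl-3-oxopentanoate | CCOC(=O)CC(=O)C(C)C
F7 | step 3 | ethyl 2-[2-(propan-2-yl)-1,3-dioxolan-2-yl]acetate | CCOC(=O)CC1(C(C)C)OCCO1
F8 | step 3 | N-methoxy-N-methyl-2-[2-(propan-2-yl)-1,3-dioxolan-2-yl]acetamide | CON(C)C(=O)CC1(C(C)C)OCCO1
F9 | step 4 | methyl 3-{[2-(propan-2-yl)-1,3-dioxolan-2-yl]acetyl}-5-(4,4,5,5-tetramethyl-1,3,2-dioxaborolan-2-yl)furan-2-carboxylate | COC(=O)c1oc(B2OC(C)(C)C(C)(C)O2)cc1C(=O)CC1(C(C)C)OCCO1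
F10 | step 5 | 5-[3,5-bis(benzyloxy)phenyl]-3-{[2-(propan-2-yl)-1,3-dioxolan-2-yl]acetyl}furan-2-carboxylic acid | OC(=O)c1oc(-c2cc(OCc3ccccc3)cc(OCc3ccccc3)c2)cc1C(=O)CC1(C(C)C)OCCO1
F11 | step 5 | 5-[3,5-bis(benzyloxy)phenyl]-3-{2-hydroxy-1-methoxy-3-[2-(propan-2-yl)-1,3-dioxolan-2-yl]-1-(trimethylsilyl)propan-2-yl}furan-2-carboxylic acid (mixture of diastereomers) | OC(=O)c1oc(-c2cc(OCc3ccccc3)cc(OCc3ccccc3)c2)cc1C(O)(CC1(C(C)C)OCCO1)C(OC)[Si](C)(C)C
A1 | alternative 1 | 6-(benzyloxy)-2-[3,5-bis(benzyloxy)phenyl]-5-methoxy-4-(3-methylbut-2-en-1-yl)-1-benzofuran | CC(C)=CCc1c(OC)c(OCc2ccccc2)cc2oc(-c3cc(OCc4ccccc4)cc(OCc4ccccc4)c3)cc12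
A2 | alternative 1 | {[4-(benzyloxy)-6-{[3,5-bis(benzyloxy)benzoyl]oxy}-3-methoxy-2-(3-methylbut-2-en-1-yl)phenyl]methyl}triphenylphosphonium bromide | CC(C)=CCc1c(OC)c(OCc2ccccc2)cc(OC(=O)c2cc(OCc3ccccc3)cc(OCc3ccccc3)c2)c1C[P+](c1ccccc1)(c1ccccc1)c1ccccc1.[Br-]
A3 | alternative 2 | methyl 2-{2-[3,5-bis(benzyloxy)phenyl]-6-hydroxy-5-methoxy-1-benzofuran-4-yl}acetate | COC(=O)Cc1c(OC)c(O)cc2oc(-c3cc(OCc4ccccc4)cc(OCc4ccccc4)c3)cc12
A4 | alternative 2 | methyl 6-{5-[3,5-bis(benzyloxy)phenyl]furan-2-yl}-4-methoxy-3,5-dioxohexanoate | COC(=O)CC(=O)C(OC)C(=O)Cc1ccc(-c2cc(OCc3ccccc3)cc(OCc3ccccc3)c2)o1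
A5 | alternative 3 | 5-[6-(benzyloxy)-5-methoxy-4-{[2-(propan-2-yl)-1,3-dioxolan-2-yl]methyl}-1-benzofuran-2-yl]benzene-1,3-diol | Oc1cc(O)cc(-c2cc3c(CC4(C(C)C)OCCO4)c(OC)c(OCc4ccccc4)cc3o2)c1
A6 | alternative 3 | 1-[6-(benzyloxy)-5-methoxy-4-{[2-(propan-2-yl)-1,3-dioxolan-2-yl]methyl}-1-benzofuran-2-yl]hexane-1,3,5-trione | CC(=O)CC(=O)CC(=O)c1cc2c(CC3(C(C)C)OCCO3)c(OC)c(OCc3ccccc3)cc2o1
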